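The synthesis rests on cutting the C5–C6 bond of the cyclopentanone ring. In the cyclopenta[c]pyridine the C5 ester carbon and the C6 acetoxy oxygen lie on one face of the five-membered ring and are linked through C5 and C6 only, so they can be held for a while in a four-membered lactone. A chiral-isothiourea-catalysed aldol-lactonisation of a keto acid thus makes C5–C6, the carbocycle, the β-lactone and both fully substituted stereocentres at once. The keto acid is a 2-dienylpyridine with a silyl-protected hydroxyacetic acid at pyridine C4 and a 1,2-diketone at pyridine C5; its ester is cleaved early, so later base meets only a non-enolisable carboxylate.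

Key step: step 11

Assumption: the sense of induction of (S)-HBTM [(2S)-2-phenyl-3,4-dihydro-2H-benzo[4,5]thiazolo[3,2-a]pyrimidine, N1=C2Sc3ccccc3N2CC[C@H]1c1ccccc1] on this tetrasubstituted enolate cannot be derived safely from the simpler known cases; the (S)-catalyst is written, and its (R)-enantiomer would be used in the same way if the other enolate face should be preferred.

Step 1
Reactants: 1 5-bromo-2-chloro-4-methylpyridine; 2 dimethyl carbonate
Product: 3 methyl 2-(5-bromo-2-chloropyridin-4-yl)acetate
Conditions: LiN(SiMe3)2 (2.2 equiv) added to 1 and 2 (1.3 equiv), THF, 0 °C; aq NH4Cl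
Reagents that add atoms: none
Why: Lateral metalation–carboxylation (Claisen-type C-acylation of the picolyl anion), in which the 4-methyl hydrogens are acidified by the ring nitrogen and both halogens, the silylamide is too weak to attack C–Br or to cause halogen migration, and the second equivalent of base stores the product as its enolate so that it is not acylated twice.

Step 2
Reactants: 3 methyl 2-(5-bromo-2-chloropyridin-4-yl)acetate
Product: 4 methyl 2-(5-bromo-2-chloropyridin-4-yl)-2-hydroxyacetate (racemic)
Conditions: KN(SiMe3)2 (1.1 equiv), THF, −78 °C; 3-phenyl-2-(phenylsulfonyl)oxaziridine (1.2 equiv), −78 °C; aq NH4Cl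
Reagents that add atoms: 3-phenyl-2-(phenylsulfonyl)oxaziridine, O=S(=O)(N1OC1c1ccccc1)c1ccccc1
Why: Davis oxidation of the potassium ester enolate by electrophilic oxygen transfer from the N-sulfonyloxaziridine; the carbinol centre forms as a racemate on purpose, because it is made planar again in step 11.

Step 3
Reactants: 4 methyl 2-(5-bromo-2-chloropyridin-4-yl)-2-hydroxyacetate
Product: 5 methyl 2-(5-bromo-2-chloropyridin-4-yl)-2-(triethylsilyloxy)acetate (racemic)
Conditions: TESCl (1.2 equiv), imidazole (2 equiv), DMF, 0 °C to rt
Reagents that add atoms: chlorotriethylsilane, CC[Si](Cl)(CC)CC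
Why: Routine silylation of a secondary alcohol with a silyl chloride and imidazole, giving a triethylsilyl ether that is small enough to allow the later enolisation and can be removed at the end with acidic fluoride.

Step 4
Reactants: 5 methyl 2-(5-bromo-2-chloropyridin-4-yl)-2-(triethylsilyloxy)acetate; 6 propyne
Product: 7 methyl 2-[2-chloro-5-(prop-1-yn-1-yl)pyridin-4-yl]-2-(triethylsilyloxy)acetate (racemic)
Conditions: propyne (3 equiv), Pd(PPh3)2Cl2 (3 mol %), CuI (6 mol %), Et3N, THF, 45 °C, sealed tube
Reagents that add atoms: none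
Why: Sonogashira coupling, in which zerovalent palladium inserts into the C–Br bond much faster than into the C–Cl bond next to nitrogen, so the chloride is saved for the Suzuki coupling.

Step 5
Reactants: 7 methyl 2-[2-chloro-5-(prop-1-yn-1-yl)pyridin-4-yl]-2-(triethylsilyloxy)acetate
Product: 8 2-[2-chloro-5-(prop-1-yn-1-yl)pyridin-4-yl]-2-(triethylsilyloxy)acetic acid (racemic)
Conditions: Me3SnOH (3 equiv), 1,2-dichloroethane, 70 °C; 0.1 M aq HCl wash, 0 °C
Reagents that add atoms: trimethyltin hydroxide, C[Sn](C)(C)O
Why: Tin-hydroxide-mediated ester hydrolysis (acyl substitution under nearly neutral conditions) that spares the silyl ether and the 2-chloropyridine; freeing the acid here means that every later basic step meets a carboxylate whose α-hydrogen is no longer acidic, so the diketone made next cannot be attacked in an uncontrolled aldol reaction.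

Step 6
Reactants: 8 2-[2-chloro-5-(prop-1-yn-1-yl)pyridin-4-yl]-2-(triethylsilyloxy)acetic acid
Product: 9 2-[2-chloro-5-(2-oxopropanoyl)pyridin-4-yl]-2-(triethylsilyloxy)acetic acid (racemic)
Conditions: RuCl3·xH2O (3 mol %), NaIO4 (3 equiv), NaHCO3 (1 equiv), EtOAc/MeCN/H2O, 0 °C to rt; work-up at pH 4
Reagents that add atoms: sodium periodate, [Na+].[O-]I(=O)(=O)=O
Why: RuO4-catalysed oxidation of an internal aryl alkyl alkyne to the 1,2-diketone, carried out before any alkene is in the molecule; the electron-poor chloropyridine and the carbinol C–H flanked by carboxylate and heteroarene are slow to oxidise, and the bicarbonate buffer protects the silyl ether.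

Step 7
Reactants: 10 (S)-2-methylbutan-1-ol
Product: 11 (S)-2-methylbutanal
Conditions: TEMPO (1 mol %), KBr (10 mol %), aq NaOCl (1.1 equiv, NaHCO3 buffer, pH 9), CH2Cl2, 0 °C
Reagents that add atoms: none
Why: Anelli oxidation (nitroxyl-catalysed hypochlorite oxidation) of a primary alcohol, which stops at the aldehyde and should leave the α-stereocentre of this chiral-pool compound intact in the buffered two-phase system at 0 °C.

Step 8
Reactants: 11 (S)-2-methylbutanal; 12 2-(triphenylphosphoranylidene)propanal
Product: 13 (2E,4S)-2,4-dimethylhex-2-enal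
Conditions: toluene, 90 °C, sealed tube
Reagents that add atoms: none
Why: Wittig olefination with a formyl-stabilised ylide, which gives the E-trisubstituted enal and is too weakly basic to epimerise the α-branched aldehyde.

Step 9
Reactants: 13 (2E,4S)-2,4-dimethylhex-2-enal; 14 2-(dichloromethyl)-4,4,5,5-tetramethyl-1,3,2-dioxaborolane
Product: 15 2-[(1E,3E,5S)-3,5-dimethylhepta-1,3-dien-1-yl]-4,4,5,5-tetramethyl-1,3,2-dioxaborolane
Conditions: CrCl2 (8 equiv), LiI (4 equiv), THF, rt
Reagents that add atoms: none
Why: Takai–Utimoto borylolefination, in which the geminal dichromium reagent formed from 14 and CrCl2 adds to the aldehyde and eliminates to the E-alkenylboronate under non-basic conditions that leave the allylic stereocentre and the existing E-alkene untouched.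

Step 10
Reactants: 9 2-[2-chloro-5-(2-oxopropanoyl)pyridin-4-yl]-2-(triethylsilyloxy)acetic acid; 15 2-[(1E,3E,5S)-3,5-dimethylhepta-1,3-dien-1-yl]-4,4,5,5-tetramethyl-1,3,2-dioxaborolane
Product: 16 2-[2-[(1E,3E,5S)-3,5-dimethylhepta-1,3-dien-1-yl]-5-(2-oxopropanoyl)pyridin-4-yl]-2-(triethylsilyloxy)acetic acid (both epimers at the silyloxy carbon)
Conditions: Pd(dppf)Cl2 (5 mol %), K3PO4 (3 equiv), 1,4-dioxane/H2O (10:1), 50 °C; aq citric acid to pH 4, 0 °C
Reagents that add atoms: none
Why: Suzuki–Miyaura coupling at a 2-chloropyridine that is activated by the ring nitrogen and the para acyl group, with retention of both alkene geometries; the substrate reacts as its carboxylate, so the carbinol C–H is not enolised and no aldol closure can occur before the catalyst-controlled step.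

Step 11
Reactants: 16 2-[2-[(1E,3E,5S)-3,5-dimethylhepta-1,3-dien-1-yl]-5-(2-oxopropanoyl)pyridin-4-yl]-2-(triethylsilyloxy)acetic acid
Product: 19 cis-fused β-lactone (5R,6S)-3-[(1E,3E,5S)-3,5-dimethylhepta-1,3-dien-1-yl]-6-hydroxy-6-methyl-7-oxo-5-(triethylsilyloxy)-6,7-dihydro-5H-cyclopenta[c]pyridine-5-carboxylic acid 5,6-lactone, via mixed tosyl anhydride 17 (not isolated), via isothiouronium enolate 18 (not isolated)
Conditions: (S)-HBTM (20 mol %), TsCl (1.5 equiv), iPr2NEt (4 equiv), LiCl (1 equiv), CH2Cl2 (0.03 M), rt, 16 added over 4 h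
Reagents that add atoms: none
Why: TsCl turns the carboxylate into mixed anhydride 17, the isothiourea takes over the acyl group, and iPr2NEt removes the α-hydrogen, which is acidified by the pyridin-4-yl ring, the silyloxy group and the acyl isothiouronium unit, to give enolate 18, so that both epimers of 16 converge on one planar intermediate. The enolate carbon adds to the methyl-ketone carbonyl of the 1,2-diketone in a 5-exo-trig (5-enolexo) closure that forms C5–C6 and the cyclopentanone, and the C6 alkoxide then attacks the acyl isothiouronium carbon in a 4-exo-trig closure that forms the β-lactone and releases the catalyst. The closest known reaction type is the nucleophile-catalysed aldol-lactonisation of keto acids to cyclopentane-fused β-lactones, together with amine-promoted bis-cyclisations that create a heteroatom-bearing, fully substituted enolate carbon next to a carbinol derived from a methyl ketone; the present substrate combines both features and carries an oxygen on the enolate, which is where the risk lies. C5 and C6 are set relative to each other by the ring fusion, because a four-membered lactone can bridge adjacent carbons of a cyclopentane only cis, so the C5 carboxyl and the C6 oxygen must end on one face, and an aldolate with the other arrangement cannot close and should revert. The absolute sense (5R,6S) is set by the catalyst, whose phenyl-bearing stereocentre blocks one face of the bound enolate. The site selectivity that is needed, attack on the distal and not the aryl-bound carbonyl, is secured by ring size (the alternative is a four-membered carbocycle) and by the high electrophilicity of the 1,2-diketone, while slow addition and low concentration hold back intermolecular acylation and the uncatalysed background.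

Step 12
Reactants: 19 cis-fused β-lactone
Product: 20 methyl (5R,6S)-3-[(1E,3E,5S)-3,5-dimethylhepta-1,3-dien-1-yl]-6-hydroxy-6-methyl-7-oxo-5-(triethylsilyloxy)-6,7-dihydro-5H-cyclopenta[c]pyridine-5-carboxylate
Conditions: MeOH/CH2Cl2 (1:1), Et3N (1.5 equiv), DMAP (10 mol %), 0 °C to rt
Reagents that add atoms: methanol, CO
Why: Methanolysis of a strained β-lactone by addition–elimination at the acyl carbon (the tertiary C6–O bond cannot be displaced), which breaks no bond at C5 or C6 and so keeps both configurations, while the weak amine base keeps the concentration of the C6 alkoxide low and thereby guards against retro-aldol opening.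

Step 13
Reactants: 20 methyl (5R,6S)-3-[(1E,3E,5S)-3,5-dimethylhepta-1,3-dien-1-yl]-6-hydroxy-6-methyl-7-oxo-5-(triethylsilyloxy)-6,7-dihydro-5H-cyclopenta[c]pyridine-5-carboxylate
Product: 21 methyl (5R,6S)-6-acetoxy-3-[(1E,3E,5S)-3,5-dimethylhepta-1,3-dien-1-yl]-6-methyl-7-oxo-5-(triethylsilyloxy)-6,7-dihydro-5H-cyclopenta[c]pyridine-5-carboxylate
Conditions: Ac2O (5 equiv), DMAP (0.5 equiv), pyridine, CH2Cl2, rt to 35 °C
Reagents that add atoms: acetic anhydride, CC(=O)OC(C)=O
Why: DMAP-catalysed acyl transfer (Steglich-type acetylation) to the only free hydroxyl group, the tertiary α-ketol oxygen at C6, while the C5 oxygen is still silylated.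

Step 14
Reactants: 21 methyl (5R,6S)-6-acetoxy-3-[(1E,3E,5S)-3,5-dimethylhepta-1,3-dien-1-yl]-6-methyl-7-oxo-5-(triethylsilyloxy)-6,7-dihydro-5H-cyclopenta[c]pyridine-5-carboxylate
Product: 22 methyl (5R,6S)-6-acetoxy-3-[(1E,3E,5S)-3,5-dimethylhepta-1,3-dien-1-yl]-5-hydroxy-6-methyl-7-oxo-6,7-dihydro-5H-cyclopenta[c]pyridine-5-carboxylate (target)
Conditions: HF·pyridine, pyridine, THF, 0 °C to rt, polyethylene vessel
Reagents that add atoms: none
Why: Fluoride-driven cleavage of the Si–O bond with HF·pyridine, whose acidic character avoids the alkoxide-triggered retro-aldol and acyl-shift pathways, the latter being disfavoured in any case because C5–OH and C6–OAc are trans on the five-membered ring.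

Compound list
1 | 5-bromo-2-chloro-4-methylpyridine | Cc1cc(Cl)ncc1Br | starting material
2 | dimethyl carbonate | COC(=O)OC | starting material
3 | methyl 2-(5-bromo-2-chloropyridin-4-yl)acetate | COC(=O)Cc1cc(Cl)ncc1Br | intermediate
4 | methyl 2-(5-bromo-2-chloropyridin-4-yl)-2-hydroxyacetate (racemic) | COC(=O)C(O)c1cc(Cl)ncc1Br | intermediate
5 | methyl 2-(5-bromo-2-chloropyridin-4-yl)-2-(triethylsilyloxy)acetate (racemic) | COC(=O)C(O[Si](CC)(CC)CC)c1cc(Cl)ncc1Br | intermediate
6 | propyne | CC#C | starting material
7 | methyl 2-[2-chloro-5-(prop-1-yn-1-yl)pyridin-4-yl]-2-(triethylsilyloxy)acetate (racemic) | CC#Cc1cnc(Cl)cc1C(O[Si](CC)(CC)CC)C(=O)OC | intermediate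
8 | 2-[2-chloro-5-(prop-1-yn-1-yl)pyridin-4-yl]-2-(triethylsilyloxy)acetic acid (racemic) | CC#Cc1cnc(Cl)cc1C(O[Si](CC)(CC)CC)C(=O)O | intermediate
9 | 2-[2-chloro-5-(2-oxopropanoyl)pyridin-4-yl]-2-(triethylsilyloxy)acetic acid (racemic) | CC(=O)C(=O)c1cnc(Cl)cc1C(O[Si](CC)(CC)CC)C(=O)O | intermediate
10 | (S)-2-methylbutan-1-ol | CC[C@H](C)CO | starting material
11 | (S)-2-methylbutanal | CC[C@H](C)C=O | intermediate
12 | 2-(triphenylphosphoranylidene)propanal | CC(C=O)=P(c1ccccc1)(c1ccccc1)c1ccccc1 | starting material
13 | (2E,4S)-2,4-dimethylhex-2-enal | CC[C@H](C)/C=C(C)/C=O | intermediate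
14 | 2-(dichloromethyl)-4,4,5,5-tetramethyl-1,3,2-dioxaborolane | ClC(Cl)B1OC(C)(C)C(C)(C)O1 | starting material
15 | 2-[(1E,3E,5S)-3,5-dimethylhepta-1,3-dien-1-yl]-4,4,5,5-tetramethyl-1,3,2-dioxaborolane | CC[C@H](C)/C=C(C)/C=C/B1OC(C)(C)C(C)(C)O1 | intermediate
16 | 2-[2-[(1E,3E,5S)-3,5-dimethylhepta-1,3-dien-1-yl]-5-(2-oxopropanoyl)pyridin-4-yl]-2-(triethylsilyloxy)acetic acid (both epimers at the silyloxy carbon) | CC[C@H](C)/C=C(C)/C=C/c1cc(c(cn1)C(=O)C(C)=O)C(O[Si](CC)(CC)CC)C(=O)O | intermediate
17 | mixed anhydride of 16 with 4-methylbenzenesulfonic acid (not isolated) | CC[C@H](C)/C=C(C)/C=C/c1cc(c(cn1)C(=O)C(C)=O)C(O[Si](CC)(CC)CC)C(=O)OS(=O)(=O)c1ccc(C)cc1 | intermediate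
18 | zwitterionic enolate of 16 bound through its acyl carbon to the imine nitrogen of (S)-HBTM (enolate geometry left open; not isolated) | CC[C@H](C)/C=C(C)/C=C/c1cc(c(cn1)C(=O)C(C)=O)C(O[Si](CC)(CC)CC)=C([O-])[N+]1=C2Sc3ccccc3N2CC[C@H]1c1ccccc1 | intermediate
19 | cis-fused β-lactone (5R,6S)-3-[(1E,3E,5S)-3,5-dimethylhepta-1,3-dien-1-yl]-6-hydroxy-6-methyl-7-oxo-5-(triethylsilyloxy)-6,7-dihydro-5H-cyclopenta[c]pyridine-5-carboxylic acid 5,6-lactone | CC[C@H](C)/C=C(C)/C=C/c1cc2c(cn1)C(=O)[C@@]3(C)OC(=O)[C@@]23O[Si](CC)(CC)CC | intermediate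
20 | methyl (5R,6S)-3-[(1E,3E,5S)-3,5-dimethylhepta-1,3-dien-1-yl]-6-hydroxy-6-methyl-7-oxo-5-(triethylsilyloxy)-6,7-dihydro-5H-cyclopenta[c]pyridine-5-carboxylate | CC[C@H](C)/C=C(C)/C=C/c1cc2c(cn1)C(=O)[C@@](C)(O)[C@@]2(O[Si](CC)(CC)CC)C(=O)OC | intermediate
21 | methyl (5R,6S)-6-acetoxy-3-[(1E,3E,5S)-3,5-dimethylhepta-1,3-dien-1-yl]-6-methyl-7-oxo-5-(triethylsilyloxy)-6,7-dihydro-5H-cyclopenta[c]pyridine-5-carboxylate | CC[C@H](C)/C=C(C)/C=C/c1cc2c(cn1)C(=O)[C@@](C)(OC(C)=O)[C@@]2(O[Si](CC)(CC)CC)C(=O)OC | intermediate
22 | methyl (5R,6S)-6-acetoxy-3-[(1E,3E,5S)-3,5-dimethylhepta-1,3-dien-1-yl]-5-hydroxy-6-methyl-7-oxo-6,7-dihydro-5H-cyclopenta[c]pyridine-5-carboxylate | CC[C@H](C)/C=C(C)/C=C/c1cc2c(cn1)C(=O)[C@@](C)(OC(C)=O)[C@@]2(O)C(=O)OC | target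

Total step count: 14. Longest linear sequence: 11 steps (steps 1–6 and 10–14, from 5-bromo-2-chloro-4-methylpyridine); the side chain is a three-step branch (steps 7–9).

Steps most likely to fail

Step 11. What may go wrong: facial discrimination by the catalyst may be incomplete on the crowded, oxygen-bearing enolate; an amine-mediated background closure by way of a ketene would escape catalyst control; intermolecular acylation could compete with ring closure. The fallback leaves the lactone manifold and closes the ring by a direct catalytic asymmetric aldol reaction of the ester, setting out from 16 and coming back at 20. Acid 16 is esterified with trimethylsilyldiazomethane (toluene/MeOH, 0 °C, titrated to the end point) to methyl 2-[2-[(1E,3E,5S)-3,5-dimethylhepta-1,3-dien-1-yl]-5-(2-oxopropanoyl)pyridin-4-yl]-2-(triethylsilyloxy)acetate F1. F1 is then treated with a cinchona-derived bifunctional Brønsted base (a quinine or quinidine squaramide in toluene at −20 °C, or an N-benzylcinchonidinium or N-benzylcinchoninium salt with solid Cs2CO3, in each case the pseudoenantiomer that leads to the 5R,6S series), whose ion-paired ester enolate adds to the methyl-ketone carbonyl and should give hydroxy ester 20 directly, so that step 12 is skipped. A closed, hydrogen-bonded transition state should again place ester and new hydroxyl on one face, and any trans isomer would be removed by chromatography.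

Step 10. What may go wrong: the 1,2-diketone may be degraded by aqueous base (hydration followed by cleavage, or aldol self-condensation through its methyl group), the activated C–Cl bond may be displaced by hydroxide, and the dienylboronate may be protodeboronated. The fallback replaces the base-dependent transmetalation by a base-free Stille coupling, setting out from 13 and 9 and coming back at 16. Enal 13 is converted by the tin variant of the Takai olefination (Bu3SnCHBr2, CrCl2, LiI, THF/DMF, rt) into tributyl[(1E,3E,5S)-3,5-dimethylhepta-1,3-dien-1-yl]stannane F2, and F2 is coupled with chloride 9 (Pd(PPh3)4, CuI, DMF, 60 °C, no added base) to give 16.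

Step 13. What may go wrong: acyl transfer to the hindered tertiary hydroxyl may be slow, and during a prolonged basic reaction the C5–C6 bond may open by retro-aldol cleavage, which would erase both new stereocentres, or the silyl ether may be lost and both oxygens acetylated. The fallback acylates the oxygen as its alkoxide at the moment it is set free, setting out from 19 and coming back at 21. LiOMe (1.0 equiv, THF, −78 °C) opens the lactone to lithium (5R,6S)-3-[(1E,3E,5S)-3,5-dimethylhepta-1,3-dien-1-yl]-5-(methoxycarbonyl)-6-methyl-7-oxo-5-(triethylsilyloxy)-6,7-dihydro-5H-cyclopenta[c]pyridin-6-olate F3, which is trapped in the same flask with acetic anhydride at −78 °C to give 21, so that compound 20 is bypassed.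

Further compounds
F1 | step 11 | methyl 2-[2-[(1E,3E,5S)-3,5-dimethylhepta-1,3-dien-1-yl]-5-(2-oxopropanoyl)pyridin-4-yl]-2-(triethylsilyloxy)acetate | CC[C@H](C)/C=C(C)/C=C/c1cc(c(cn1)C(=O)C(C)=O)C(O[Si](CC)(CC)CC)C(=O)OC
F2 | step 10 | tributyl[(1E,3E,5S)-3,5-dimethylhepta-1,3-dien-1-yl]stannane | CC[C@H](C)/C=C(C)/C=C/[Sn](CCCC)(CCCC)CCCC
F3 | step 13 | lithium (5R,6S)-3-[(1E,3E,5S)-3,5-dimethylhepta-1,3-dien-1-yl]-5-(methoxycarbonyl)-6-methyl-7-oxo-5-(triethylsilyloxy)-6,7-dihydro-5H-cyclopenta[c]pyridin-6-olate | CC[C@H](C)/C=C(C)/C=C/c1cc2c(cn1)C(=O)[C@@](C)([O-])[C@@]2(O[Si](CC)(CC)CC)C(=O)OC.[Li+]
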